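## The problem

2,3,6-Tribromo-1H-indole 11 is a flat, achiral bicycle: a benzene ring (ring A) fused across C3a–C7a to a pyrrole ring (ring B). It has no stereocentre, so no element of the route has to control another. The whole difficulty is to place three bromine atoms of three different kinds on the nucleus: an aryl bromide at C6, a bromide at the nucleophilic position C3, and a bromide at C2 next to nitrogen. C6–Br is best bought with the benzene ring and C3–Br answers to the innate reactivity of indole. C2–Br is the awkward one, because electrophiles do not go there first and a C2 carbanion would have to coexist with the other C–Br bonds. The molecule is also fragile: 2-bromoindoles with a free N–H are sensitive to acid and air, and all three C–Br bonds are at risk from dissolving metals, hydrogenation catalysts, alkyllithiums and low-valent palladium or copper. The enabling feature is that C2 carries both N1 and a bromine and is doubly bonded to C3, which is the oxidation level of the CBr2 carbon of a 1,1-dibromoalkene. C2 can therefore arrive from carbon tetrabromide with two bromines, losing one as the leaving group when N1 closes ring B and keeping the other.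

## Retrosynthesis

**N1–S.** Target 11 is first related to its N-methylsulfonyl derivative 10. No skeletal bond is cut. The sulfonyl group is needed for the ring closure in any case, and keeping it to the end means that the only unprotected 2-bromoindole of the route is the target itself. The forward reaction must cleave N–S without reducing or displacing any of three C–Br bonds, which points to nucleophilic attack at sulfur by fluoride rather than to dissolving-metal or hydride conditions.

**C3–Br.** In 10 the C3–Br bond is cut, giving 2,6-dibromo-1-(methylsulfonyl)-1H-indole 9. This is the one C–Br bond that innate reactivity will form. Cutting C2–Br instead would call for C2 metalation beside two other bromines and the acidic S–CH3 protons. Cutting C6–Br would ask the benzene ring to be substituted against its own preference. The forward reaction only asks that an electrophilic bromine source find the single open position of ring B before it touches ring A.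

**N1–C2 (key).** In 9 the N1–C2 bond is cut, opening ring B to the acyclic sulfonamide 7, in which the future C2 is the CBr2 terminus of a 1,1-dibromoalkene; bromoalkyne 8 is the expected way-station. The neighbouring cuts are weaker for this target:
- C3–C3a would need palladium beside an aryl bromide.
- N1–C7a would deliver C2 with carbon or hydrogen rather than bromine.
- C2–Br returns to the C2 metalation problem.

The chosen cut removes the ring and the C2–Br problem in one stroke. The forward reaction must let nitrogen displace exactly one vinylic bromide, without a transition metal, and leave the aryl bromide alone.

**N–S of the sulfonamide.** Sulfonamide 7 is cut at the N–S bond to aniline 5 and methanesulfonyl chloride 6. The sulfonyl group is chosen over acyl or carbamate groups because it makes N–H acidic enough for a carbonate base and gives a stable N-substituted 2-bromoindole. The forward reaction must stop at mono-sulfonylation.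

**Amine from nitro.** Aniline 5 is traced to nitroarene 4. A free amino group ortho to a formyl group would self-condense, whereas a nitro group is inert to the olefination and activates the aldehyde. The forward reduction must spare two vinylic and one aryl C–Br bond and the alkene, which excludes catalytic hydrogenation.

**C2=C3.** The double bond of 4 is cut to 4-bromo-2-nitrobenzaldehyde 1 and carbon tetrabromide 2, joined through ylide 3. Both 1 and 2 are articles of commerce. The aldehyde carbon of 1 becomes C3, the carbon of 2 becomes C2, and the bromine para to the formyl group ends at C6. The forward reaction is a standard dibromoolefination of an electron-poor aldehyde.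

## Roads not taken

**Alternative 1:** This road builds ring A. The bonds C3a–C7a and C4–C5 are cut, leading back to tert-butyl N-(4-bromofuran-2-yl)-N-(but-3-en-1-yl)carbamate A1. On heating, the furan and the tethered alkene of A1 would undergo an intramolecular Diels–Alder reaction. The oxygen bridge then opens under the push of nitrogen and leaves as water, giving tert-butyl 6-bromoindoline-1-carboxylate A2.
- Merits: no metal is used, the bromine position is fixed by the furan of A1, and two rings form in one thermal cascade. It is better than the chosen plan in one respect: it could supply benzene-ring substitution patterns that no commercial benzaldehyde offers.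
- Weak points: this target does not need that strength, because the benzene ring with its bromine can be bought. Furan A1 itself needs several steps (an aminofuran carbamate from a furan carboxylic acid by Curtius rearrangement, then N-alkylation). Indoline A2 has neither pyrrole-ring bromine, so dehydrogenation, carbamate removal, C3 bromination and the unsolved C2 bromination all remain.
- Comparison: the chosen plan is shorter and installs C2–Br in the act of ring closure.

**Alternative 2:** This road cuts C3–C3a. Methyl (Z)-3-[(5-bromo-2-iodophenyl)amino]acrylate A3 would cyclise with Pd(OAc)2 and K2CO3 in a Heck-type closure to methyl 6-bromo-1H-indole-3-carboxylate A4. The ester of A4 would later be exchanged for bromine by saponification and ipso-bromodecarboxylation.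
- Merits: selective oxidative addition into the C–I bond of A3 before its C–Br bond is well precedented, enamino ester A3 is one step from an aniline, and bromodecarboxylation at C3 of an indole acid is facile. In the reliability of the ring-forming event this road is at least the equal of the chosen one.
- Weak points: the iodide/bromide selectivity in A3 is only kinetic, and zerovalent palladium can enter the C6–Br bond of A4 once the iodide is consumed. Ester A4 also leaves C2 as C–H, and its 3-acyl group diverts electrophiles to the benzene ring. C2–Br would therefore need N-protection and directed metalation beside an aryl bromide, or a poorly controlled second bromination after decarboxylation.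
- Comparison: the chosen plan sets against the good Heck precedent the absence of any metal and a C2–Br bond that needs no separate step.

**Alternative 3:** This road cuts N1–C7a. Methyl (Z)-2-azido-3-(4-bromophenyl)acrylate A5 would lose nitrogen in hot xylene (Hemetsberger reaction), and the nitrene would bond to the ortho carbon to give methyl 6-bromo-1H-indole-2-carboxylate A6.
- Merits: the two ortho positions of the para-substituted ring of A5 are equivalent, so there is no regiochemical issue, and no metal is used. Ester A6 is two steps from commodity materials, against four steps to the bicycle in the chosen plan, so in step count to the indole nucleus this road is better.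
- Weak points: azide A5 is a vinyl azide that must be thermolysed, and its preparation handles a low-molecular-weight azide. More seriously, C2 arrives in A6 with a carboxylate, the right position but the wrong group. Replacing CO2H by Br at C2 is far less facile than at C3, and protodecarboxylation needs harsh conditions and only returns to the C2 bromination problem. C3 bromination is still required.
- Comparison: the chosen plan gives up the two-step access to the ring but has no functional-group exchange at C2 and no azide.

Key step: step 4

Assumption: the closure of 7 is written through bromoalkyne 8, the course expected for a carbonate base in a dipolar aprotic solvent; direct vinylic substitution on 7 would give the same product 9 and changes nothing in the route.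

## Route

Step 1
Reactants: 1 4-bromo-2-nitrobenzaldehyde; 2 carbon tetrabromide
Product: 4 4-bromo-1-(2,2-dibromovinyl)-2-nitrobenzene, via (dibromomethylidene)triphenylphosphorane 3 (not isolated)
Conditions: PPh3, CH2Cl2, 0 °C to rt
Reagents that add atoms: none
Why: Ramirez dibromoolefination (first stage of the Corey–Fuchs sequence): PPh3 and 2 give ylide 3, which undergoes a Wittig reaction with the electron-poor aldehyde 1; the nitro group and the aryl bromide are inert to the ylide, and ortho-nitrobenzaldehydes are standard substrates.

Step 2
Reactants: 4 4-bromo-1-(2,2-dibromovinyl)-2-nitrobenzene
Product: 5 5-bromo-2-(2,2-dibromovinyl)aniline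
Conditions: SnCl2·2H2O, EtOH, reflux; aq. NaHCO3 work-up
Reagents that add atoms: none
Why: Nitro-to-amine reduction by a divalent tin salt in a protic solvent, chosen because it leaves the 1,1-dibromoalkene and the aryl C–Br bond intact where catalytic hydrogenation would not.

Step 3
Reactants: 5 5-bromo-2-(2,2-dibromovinyl)aniline; 6 methanesulfonyl chloride
Product: 7 N-[5-bromo-2-(2,2-dibromovinyl)phenyl]methanesulfonamide
Conditions: pyridine, CH2Cl2, 0 °C to rt
Reagents that add atoms: none
Why: N-Sulfonylation of a primary aniline with a sulfonyl chloride; pyridine as a weak base and one equivalent of 6 at low temperature should hold the reaction at the mono-sulfonamide, whose nitrogen is weakly nucleophilic and hindered by the ortho alkenyl group.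

Step 4
Reactants: 7 N-[5-bromo-2-(2,2-dibromovinyl)phenyl]methanesulfonamide
Product: 9 2,6-dibromo-1-(methylsulfonyl)-1H-indole, via N-[5-bromo-2-(bromoethynyl)phenyl]methanesulfonamide 8 (not isolated)
Conditions: Cs2CO3, DMF, 60 °C
Reagents that add atoms: none
Why: Cs2CO3 deprotonates the sulfonamide N–H and removes HBr from the 1,1-dibromoalkene (the vinylic hydrogen and the bromine trans to it), giving bromoalkyne 8. The sulfonamide anion then adds to the bromine-bearing alkyne carbon, the only one within reach, and the resulting C3 vinyl anion is protonated by hydrogencarbonate, so that N1–C2 is formed and one bromine stays on C2. A direct addition–elimination of the anion at the CBr2 carbon of 7 (vinylic substitution) would converge on the same product. The closest known reaction type is the base- or fluoride-promoted, transition-metal-free cyclization of N-sulfonyl-2-(2,2-dibromovinyl)anilines to 2-bromoindoles, itself related to the carbonate-mediated conversion of 1,1-dibromoalkenes into 1-bromoalkynes. Ring B is closed in a 5-endo-dig mode and no stereocentre is formed. The step needs chemoselectivity among three C–Br bonds: only the vinylic pair is open to elimination and addition, the aryl C–Br bond has no pathway without a transition metal, and once the ring is aromatic the C2–Br bond is no longer electrophilic, so the reaction should stop after loss of one bromide. The methylsulfonyl group makes N–H acidic enough for a carbonate base and stabilises the 2-bromoindole, and the aprotic, nucleophile-free medium should spare the N–S bond.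

Step 5
Reactants: 9 2,6-dibromo-1-(methylsulfonyl)-1H-indole
Product: 10 2,3,6-tribromo-1-(methylsulfonyl)-1H-indole
Conditions: Br2, CH2Cl2, 0 °C to rt
Reagents that add atoms: bromine, BrBr
Why: Electrophilic aromatic substitution at C3, the only open position of ring B and still the most nucleophilic site of an N-sulfonylindole (the cationic intermediate is stabilised by N1 and by the lone pairs of the C2 bromine); the sulfonyl group guards against oxidation, and ring A, deactivated by C6–Br, should react far more slowly.

Step 6
Reactants: 10 2,3,6-tribromo-1-(methylsulfonyl)-1H-indole
Product: 11 2,3,6-tribromo-1H-indole
Conditions: Bu4NF, THF, 60 °C; then H2O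
Reagents that add atoms: none
Why: Fluoride-mediated N-desulfonylation of an N-sulfonylindole: fluoride attacks sulfur and expels the indolide, a good leaving group here because three bromines acidify the N–H; the anion is protonated on aqueous work-up, and fluoride neither reduces nor displaces aryl or heteroaryl bromides.

## Compound list

1 | 4-bromo-2-nitrobenzaldehyde | O=Cc1ccc(Br)cc1[N+](=O)[O-] | starting material
2 | carbon tetrabromide | BrC(Br)(Br)Br | starting material
3 | (dibromomethylidene)triphenylphosphorane | BrC(Br)=P(c1ccccc1)(c1ccccc1)c1ccccc1 | intermediate
4 | 4-bromo-1-(2,2-dibromovinyl)-2-nitrobenzene | O=[N+]([O-])c1cc(Br)ccc1C=C(Br)Br | intermediate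
5 | 5-bromo-2-(2,2-dibromovinyl)aniline | Nc1cc(Br)ccc1C=C(Br)Br | intermediate
6 | methanesulfonyl chloride | CS(=O)(=O)Cl | starting material
7 | N-[5-bromo-2-(2,2-dibromovinyl)phenyl]methanesulfonamide | CS(=O)(=O)Nc1cc(Br)ccc1C=C(Br)Br | intermediate
8 | N-[5-bromo-2-(bromoethynyl)phenyl]methanesulfonamide | CS(=O)(=O)Nc1cc(Br)ccc1C#CBr | intermediate
9 | 2,6-dibromo-1-(methylsulfonyl)-1H-indole | CS(=O)(=O)n1c(Br)cc2ccc(Br)cc21 | intermediate
10 | 2,3,6-tribromo-1-(methylsulfonyl)-1H-indole | CS(=O)(=O)n1c(Br)c(Br)c2ccc(Br)cc21 | intermediate
11 | 2,3,6-tribromo-1H-indole | Brc1ccc2c(Br)c(Br)[nH]c2c1 | target

## Step count and risks

Total step count: 6. Longest linear sequence: 6 steps (from 1 to 11).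

**Step 4 (key step).** The most likely failure is that bromoalkyne 8 is consumed between molecules faster than it closes, by addition of a second sulfonamide anion or of amine impurities from the solvent. A second risk is slow cleavage of the N–S bond of the product by carbonate, followed by degradation of the unprotected heterocycle. The fallback sets out from 7 and forms the N1–C2 bond by copper catalysis (CuI, N,N′-dimethylethane-1,2-diamine, K3PO4, toluene, 80 °C). This is an intramolecular Goldberg-type N-vinylation, in which a monovalent copper sulfonamidate engages the vinylic C–Br bond cis to the ring and reductive elimination gives the 2-bromoindole. It replaces the anionic elimination–addition by a metal-templated coupling that does not depend on a free bromoalkyne; the price is that the aryl C–Br bond must then be held back by temperature. The fallback comes back to the route at 9 and makes no new compound.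

**Step 5.** The most likely failure is sluggish substitution on a pyrrole ring deactivated by both the sulfonyl group and the C2 bromine. Forcing conditions would then erode positional selectivity through attack on ring A, or the acid formed would promote halogen scrambling. The fallback sets out from 9 and reverses the last two operations. The sulfonyl group is cleaved first with Bu4NF in THF to give 2,6-dibromo-1H-indole F1. This electron-rich N–H indole is brominated at once, without storage, with N-bromosuccinimide in THF at −78 to 0 °C, which should go to C3 under mild, non-acidic conditions. The fallback comes back to the route at 11.

**Step 6.** The most likely failure is competing attack of fluoride, or of hydroxide carried in by the hydrated reagent, at C2 (ipso displacement of the bromide activated by the N-sulfonyl group). Base-induced degradation of the liberated tribromoindolide at the temperature needed for N–S cleavage is the other risk. The fallback sets out from 5 and replaces methylsulfonyl by 2-nitrophenylsulfonyl, which a thiolate removes at room temperature by ipso attack on the nitroarene rather than at sulfur. Aniline 5 with 2-nitrobenzenesulfonyl chloride and pyridine gives N-[5-bromo-2-(2,2-dibromovinyl)phenyl]-2-nitrobenzenesulfonamide F2. Cs2CO3 in DMF closes the ring through N-[5-bromo-2-(bromoethynyl)phenyl]-2-nitrobenzenesulfonamide F3 (not isolated) to 2,6-dibromo-1-[(2-nitrophenyl)sulfonyl]-1H-indole F4. Bromine in CH2Cl2 gives 2,3,6-tribromo-1-[(2-nitrophenyl)sulfonyl]-1H-indole F5. Thiophenol with K2CO3 in DMF at room temperature then releases the free indole, and the fallback comes back to the route at 11.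

## Further compounds

F0 | step 4 | none | none
F1 | step 5 | 2,6-dibromo-1H-indole | Brc1ccc2cc(Br)[nH]c2c1
F2 | step 6 | N-[5-bromo-2-(2,2-dibromovinyl)phenyl]-2-nitrobenzenesulfonamide | O=[N+]([O-])c1ccccc1S(=O)(=O)Nc1cc(Br)ccc1C=C(Br)Br
F3 | step 6 | N-[5-bromo-2-(bromoethynyl)phenyl]-2-nitrobenzenesulfonamide | O=[N+]([O-])c1ccccc1S(=O)(=O)Nc1cc(Br)ccc1C#CBr
F4 | step 6 | 2,6-dibromo-1-[(2-nitrophenyl)sulfonyl]-1H-indole | O=[N+]([O-])c1ccccc1S(=O)(=O)n1c(Br)cc2ccc(Br)cc21
F5 | step 6 | 2,3,6-tribromo-1-[(2-nitrophenyl)sulfonyl]-1H-indole | O=[N+]([O-])c1ccccc1S(=O)(=O)n1c(Br)c(Br)c2ccc(Br)cc21
A1 | alternative 1 | tert-butyl N-(4-bromofuran-2-yl)-N-(but-3-en-1-yl)carbamate | CC(C)(C)OC(=O)N(CCC=C)c1cc(Br)co1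
A2 | alternative 1 | tert-butyl 6-bromoindoline-1-carboxylate | CC(C)(C)OC(=O)N1CCc2ccc(Br)cc21
A3 | alternative 2 | methyl (Z)-3-[(5-bromo-2-iodophenyl)amino]acrylate | COC(=O)/C=C\Nc1cc(Br)ccc1I
A4 | alternative 2 | methyl 6-bromo-1H-indole-3-carboxylate | COC(=O)c1c[nH]c2cc(Br)ccc12
A5 | alternative 3 | methyl (Z)-2-azido-3-(4-bromophenyl)acrylate | COC(=O)/C(N=[N+]=[N-])=C/c1ccc(Br)cc1
A6 | alternative 3 | methyl 6-bromo-1H-indole-2-carboxylate | COC(=O)c1cc2ccc(Br)cc2[nH]1
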